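**Retrosynthetic overview**
1. C6–C7 cut: the C4–C14 part, with the only stereocentre (C5, S), comes from (S)-epichlorohydrin 1 and n-octylmagnesium bromide 2; chlorohydrin 3 closes to epoxide 4, and the C5–O bond is bought and never broken.
2. The aryl/C1–C3 acyl part is dihydroferulic acid 5, activated as its S-2-pyridyl thioester 6 with the phenol left free.
3. Key cut C3–C4: in one flask, AcBr opens 4 to bromo acetate 7 (this installs the acetate and exposes a primary C–Br), then a blue-light nickel-catalysed reductive acyl coupling of 7 with 6 gives target 8.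
4. Rings: the benzene ring is bought; the only ring made is the oxirane of 4 (step 1), which is opened again in step 3; the carbon chain of the target is acyclic.

Assumption: positions are numbered as in the gingerols (C1 benzylic CH2, C3 ketone, C5 acetoxy carbon, C14 chain end), and 1, 2 and 5 are taken as catalogue compounds.

**Step 1**
Reactants: 1 (S)-epichlorohydrin [(S)-2-(chloromethyl)oxirane]; 2 n-octylmagnesium bromide (n-C8H17MgBr, 1.2 equiv)
Product: 4 (S)-2-nonyloxirane, via (S)-1-chloroundecan-2-ol 3 (not isolated)
Conditions: CuI (5 mol%), THF, −40 → 0 °C; then 4 M aq. NaOH, rt, 3 h; distil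
Reagents that add atoms: none
Why: Copper-catalysed Grignard opening of the oxirane at its CH2 terminus (SN2, cuprate-type) followed by intramolecular Williamson closure onto the achiral CH2Cl carbon; the C–O bond of the stereocentre bought in 1 is never broken and the CIP ranks stay the same, so 4 is the S enantiomer.

**Step 2**
Reactants: 5 3-(4-hydroxy-3-methoxyphenyl)propanoic acid (dihydroferulic acid)
Product: 6 S-(pyridin-2-yl) 3-(4-hydroxy-3-methoxyphenyl)propanethioate
Conditions: 2,2'-dipyridyl disulfide (1.2 equiv), PPh3 (1.2 equiv), CH2Cl2, 0 °C → rt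
Reagents that add atoms: 2,2'-dipyridyl disulfide, c1ccc(SSc2ccccn2)nc1
Why: Mukaiyama redox condensation, in which the acyloxyphosphonium ion is captured by pyridine-2-thiolate much faster than by the neutral phenol, so no protecting group is needed; no stereocentre is involved.

**Step 3**
Reactants: 4 (S)-2-nonyloxirane (1.3 equiv); 6 S-(pyridin-2-yl) 3-(4-hydroxy-3-methoxyphenyl)propanethioate (1.0 equiv)
Product: 8 (5S)-1-(4-hydroxy-3-methoxyphenyl)-3-oxotetradecan-5-yl acetate, via (S)-1-bromoundecan-2-yl acetate 7 (not isolated)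
Conditions: AcBr (1.25 equiv), Bu4NBr (5 mol%), CH2Cl2, 0 °C → rt, evaporate; then 6, NiBr2(dme) (10 mol%), 4,4'-di-tert-butyl-2,2'-bipyridine (12 mol%), 4CzIPN (2 mol%), Hantzsch ester (1.5 equiv), NaHCO3 (2 equiv), DMA, 450 nm LEDs, 25 °C
Reagents that add atoms: acetyl bromide, CC(=O)Br
Why: Proposed new method: a one-pot acyl–acetoxy insertion across the terminal C–O bond of an epoxide by nickel/photoredox reductive cross-electrophile acylation, in which AcBr first opens 4 by bromide SN2 attack at the unsubstituted carbon (the C5–O bond is never broken, so the S centre is retained) to give 7, and then, under blue light, 4CzIPN reductively quenched by Hantzsch ester reduces divalent nickel to zerovalent nickel, which inserts into the C(acyl)–S bond of 6, while monovalent nickel abstracts bromine from 7 to give the primary β-acetoxyalkyl radical that is trapped by the acyl–nickel complex and leaves trivalent nickel by C3–C4 reductive elimination, expected to outrun β-acetoxy elimination and 1,2-acyloxy shift, the free phenol being tolerated because the medium is reducing and free of strong base; the closest known reaction types are the nickel-catalysed reductive ketone synthesis from alkyl halides and S-2-pyridyl thioesters driven by a metal-powder reductant and the halide-relay nickel-catalysed coupling of epoxides with aryl halides.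

**Compound list**
1 | (S)-epichlorohydrin, (S)-2-(chloromethyl)oxirane | ClC[C@@H]1CO1 | starting material
2 | n-octylmagnesium bromide (n-C8H17MgBr) | CCCCCCCC[Mg]Br | starting material
3 | (S)-1-chloroundecan-2-ol (present in the flask as its alkoxide) | CCCCCCCCC[C@@H](CCl)O | intermediate
4 | (S)-2-nonyloxirane, (S)-1,2-epoxyundecane | CCCCCCCCC[C@H]1CO1 | intermediate
5 | 3-(4-hydroxy-3-methoxyphenyl)propanoic acid (dihydroferulic acid) | COc1cc(CCC(=O)O)ccc1O | starting material
6 | S-(pyridin-2-yl) 3-(4-hydroxy-3-methoxyphenyl)propanethioate | COc1cc(CCC(=O)Sc2ccccn2)ccc1O | intermediate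
7 | (S)-1-bromoundecan-2-yl acetate | CCCCCCCCC[C@@H](CBr)OC(C)=O | intermediate
8 | (5S)-1-(4-hydroxy-3-methoxyphenyl)-3-oxotetradecan-5-yl acetate | CCCCCCCCC[C@@H](CC(=O)CCc1ccc(O)c(OC)c1)OC(C)=O | target

**Totals**
Total step count: 3. Longest linear sequence: 2 (step 1 then step 3; step 2 then step 3 is equally long).

**Steps most likely to fail**

First, step 3 (the proposed new method). Possible failures are:
- a few percent of the regioisomeric 2-bromoundecyl acetate from the AcBr opening, which would couple to a branched ketone isomer that must be separated;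
- loss of the β-acetoxy group (1-undecene) if the radical meets low-valent nickel before the acyl complex;
- hydrodebromination of 7 by Hantzsch ester;
- interference by the free phenol;
- base-induced loss of AcOH from 8 to the enone, so amine bases are kept out.

The fallback is known polar umpolung chemistry; it sets out from 5, uses 4 from step 1 as the electrophile, and comes back to the route at 8. Acid 5 is doubly benzylated (BnBr, K2CO3, DMF) to benzyl 3-[4-(benzyloxy)-3-methoxyphenyl]propanoate F1. This is reduced at −78 °C with diisobutylaluminium hydride, (Me2CHCH2)2AlH, in CH2Cl2 to 3-[4-(benzyloxy)-3-methoxyphenyl]propanal F2, which is thioacetalised (propane-1,3-dithiol, BF3·OEt2, CH2Cl2) to 2-{2-[4-(benzyloxy)-3-methoxyphenyl]ethyl}-1,3-dithiane F3. Corey–Seebach lithiation (n-BuLi, THF, −30 °C) and opening of 4 at its CH2 terminus gives (2S)-1-(2-{2-[4-(benzyloxy)-3-methoxyphenyl]ethyl}-1,3-dithian-2-yl)undecan-2-ol F4, with the stereocentre untouched. Acetylation (Ac2O, pyridine, cat. DMAP) gives (2S)-1-(2-{2-[4-(benzyloxy)-3-methoxyphenyl]ethyl}-1,3-dithian-2-yl)undecan-2-yl acetate F5. Dithiane hydrolysis (MeI, CaCO3, MeCN/H2O, 40 °C) gives (5S)-1-[4-(benzyloxy)-3-methoxyphenyl]-3-oxotetradecan-5-yl acetate F6, and hydrogenolysis (H2, Pd/C, EtOAc) gives 8.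

Second, step 2. The activated thioester carries a free phenol and may self-acylate to oligomeric aryl esters on concentration or on silica.

The fallback masks the phenol and changes the acyl electrophile; it sets out from 5 and comes back at 8. Acid 5 is silylated on both oxygens (TBSCl, imidazole, DMF) to tert-butyldimethylsilyl 3-{4-[(tert-butyldimethylsilyl)oxy]-3-methoxyphenyl}propanoate F7. Oxalyl chloride with catalytic DMF (CH2Cl2, 0 °C) converts the silyl ester directly into 3-{4-[(tert-butyldimethylsilyl)oxy]-3-methoxyphenyl}propanoyl chloride F8. F8 takes the place of 6 in step 3 (with 4 opened to 7 as before) and gives (5S)-1-{4-[(tert-butyldimethylsilyl)oxy]-3-methoxyphenyl}-3-oxotetradecan-5-yl acetate F9. HF·pyridine (THF, 0 °C) then frees the phenol to give 8.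

Third, step 1. Possible failures are partial attack of the organometallic at CH2Cl (this gives the enantiomeric epoxide and erodes ee), magnesium halide opening of the oxirane to halohydrins, and incomplete closure in the flask.

The fallback replaces the copper/Grignard opening by a Lewis-acid-assisted alkynylation; it sets out from 1 and comes back at 3, which is isolated this time. Lithium oct-1-ynide (from oct-1-yne and n-BuLi) with BF3·OEt2 (THF, −78 °C, Yamaguchi–Hirao conditions) opens 1 only at the oxirane CH2 to give (S)-1-chloroundec-4-yn-2-ol F10. Hydrogenation (H2, Pd/C, EtOAc) saturates the alkyne to 3, which is closed to 4 with aq. NaOH as in step 1.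

**Further compounds**
F1 | step 3 | benzyl 3-[4-(benzyloxy)-3-methoxyphenyl]propanoate | COc1cc(CCC(=O)OCc2ccccc2)ccc1OCc1ccccc1
F2 | step 3 | 3-[4-(benzyloxy)-3-methoxyphenyl]propanal | COc1cc(CCC=O)ccc1OCc1ccccc1
F3 | step 3 | 2-{2-[4-(benzyloxy)-3-methoxyphenyl]ethyl}-1,3-dithiane | COc1cc(CCC2SCCCS2)ccc1OCc1ccccc1
F4 | step 3 | (2S)-1-(2-{2-[4-(benzyloxy)-3-methoxyphenyl]ethyl}-1,3-dithian-2-yl)undecan-2-ol | CCCCCCCCC[C@@H](CC1(CCc2ccc(OCc3ccccc3)c(OC)c2)SCCCS1)O
F5 | step 3 | (2S)-1-(2-{2-[4-(benzyloxy)-3-methoxyphenyl]ethyl}-1,3-dithian-2-yl)undecan-2-yl acetate | CCCCCCCCC[C@@H](CC1(CCc2ccc(OCc3ccccc3)c(OC)c2)SCCCS1)OC(C)=O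
F6 | step 3 | (5S)-1-[4-(benzyloxy)-3-methoxyphenyl]-3-oxotetradecan-5-yl acetate | CCCCCCCCC[C@@H](CC(=O)CCc1ccc(OCc2ccccc2)c(OC)c1)OC(C)=O
F7 | step 2 | tert-butyldimethylsilyl 3-{4-[(tert-butyldimethylsilyl)oxy]-3-methoxyphenyl}propanoate | CC(C)(C)[Si](C)(C)OC(=O)CCc1ccc(O[Si](C)(C)C(C)(C)C)c(OC)c1
F8 | step 2 | 3-{4-[(tert-butyldimethylsilyl)oxy]-3-methoxyphenyl}propanoyl chloride | COc1cc(CCC(Cl)=O)ccc1O[Si](C)(C)C(C)(C)C
F9 | step 2 | (5S)-1-{4-[(tert-butyldimethylsilyl)oxy]-3-methoxyphenyl}-3-oxotetradecan-5-yl acetate | CCCCCCCCC[C@@H](CC(=O)CCc1ccc(O[Si](C)(C)C(C)(C)C)c(OC)c1)OC(C)=O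
F10 | step 1 | (S)-1-chloroundec-4-yn-2-ol | CCCCCCC#CC[C@@H](CCl)O
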